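**Plan**

- Numbering of the bicyclo[3.2.1]octene: C1 bridgehead CH, C2 enone carbonyl, C3 methoxy carbon, C4 alkene CH, C5 allyl-bearing bridgehead, C6 methyl carbon, C7 aryl carbon, C8 bridging ketone.
- Cuts, in retrosynthetic order: the C3 oxygen and C3=C4 unsaturation (back to a 2-silyloxy-4-methoxy ketone); then C4–C5 and C6–CH3 together; then C1–C2 (aldol), C5–allyl (Stille) and C7–aryl (Heck–Matsuda).
- Enabling feature: C5 is the α-carbon of the C8 ketone and the neighbour of C6, the β-carbon of the cyclopentenone ring C8–C1–C7–C6–C5. Methyl addition at C6 therefore gives the C8=C5 enol ether, which can close the six-membered ring C1–C2–C3–C4–C5–C8 onto an acetal carbon C4 tethered from C1.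
- Forward order: the five-membered ring is bought as cyclopent-3-en-1-ol; aryl, allyl and the C2–C4 chain are attached in turn; the six-membered ring closes in the key step; the C2/C3/C4 oxidation pattern is set last.
- Stereochemistry: C7 from the ligand-controlled Heck–Matsuda desymmetrisation; C1 from an aldol anti to the aryl group; C6 from cuprate delivery anti to the aryl group; C5 from the tether, which can bridge only on its own face.

Key step: step 9

Remark: the (R)-tert-butyl pyridine–oxazoline ligand is assumed to give the (1R,4S) alcohol 4; if the sense of induction is opposite, its (S)-antipode is used. Bicyclic compounds keep the numbering of the target throughout.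

**Route**

Step 1
Reactants: 1 3,4-dimethoxyaniline
Product: 2 3,4-dimethoxybenzenediazonium tetrafluoroborate
Conditions: NaNO2, aq. HBF4, H2O, 0 °C; filtration, cold Et2O wash
Reagents that add atoms: sodium nitrite [Na+].[O-]N=O; tetrafluoroboric acid [H+].F[B-](F)(F)F
Why: Diazotisation of the electron-rich aniline in aqueous HBF4 should precipitate the bench-stable arenediazonium tetrafluoroborate needed as aryl donor for a Heck–Matsuda reaction.

Step 2
Reactants: 2 3,4-dimethoxybenzenediazonium tetrafluoroborate; 3 cyclopent-3-en-1-ol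
Product: 4 (1R,4S)-4-(3,4-dimethoxyphenyl)cyclopent-2-en-1-ol (cis)
Conditions: Pd(OCOCF3)2 (cat.), (R)-4-tert-butyl-2-[5-(trifluoromethyl)pyridin-2-yl]-4,5-dihydrooxazole (cat.), ZnCO3, MeOH, 40 °C
Reagents that add atoms: none
Why: In this enantioselective Heck–Matsuda desymmetrisation the cationic aryl–palladium species, guided by the hydroxyl group and the chiral pyridine–oxazoline, should add to one enantiotopic alkene carbon on the hydroxyl face and undergo syn β-hydride elimination away from the aryl carbon, so the ligand sets the aryl-bearing centre (later C7).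

Step 3
Reactants: 4 (1R,4S)-4-(3,4-dimethoxyphenyl)cyclopent-2-en-1-ol
Product: 5 (S)-4-(3,4-dimethoxyphenyl)cyclopent-2-en-1-one
Conditions: activated MnO2, CH2Cl2, 25 °C
Reagents that add atoms: none
Why: Neutral allylic oxidation with MnO2 should give the enone without acid or base that could racemise the γ-stereocentre or move the double bond into conjugation with the arene.

Step 4
Reactants: 5 (S)-4-(3,4-dimethoxyphenyl)cyclopent-2-en-1-one
Product: 6 (S)-4-(3,4-dimethoxyphenyl)-2-iodocyclopent-2-en-1-one
Conditions: I2, pyridine, CH2Cl2, 0 to 25 °C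
Reagents that add atoms: iodine II
Why: In the Johnson α-iodination pyridine adds reversibly to the β-carbon, the enolate is iodinated and pyridine is expelled, conditions mild enough to leave the γ-stereocentre and the dimethoxyarene untouched.

Step 5
Reactants: 6 (S)-4-(3,4-dimethoxyphenyl)-2-iodocyclopent-2-en-1-one; 7 allyltributylstannane
Product: 8 (S)-2-allyl-4-(3,4-dimethoxyphenyl)cyclopent-2-en-1-one
Conditions: Pd2(dba)3 (dba = dibenzylideneacetone, cat.), AsPh3, CuI (cat.), NMP, 25 °C
Reagents that add atoms: none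
Why: Stille coupling of the α-iodoenone with the allylstannane should proceed at room temperature with the weakly bound arsine ligand and CuI co-catalyst, which limits migration of the allyl double bond into conjugation.

Step 6
Reactants: 9 methyl 3,3-dimethoxypropanoate
Product: 10 3,3-dimethoxypropanal
Conditions: iBu2AlH, CH2Cl2, −78 °C; aq. potassium sodium tartrate (KNaC4H4O6); used crude at once
Reagents that add atoms: none
Why: Partial ester reduction with iBu2AlH at −78 °C should stop at the aluminium hemiacetal, which releases the aldehyde only on work-up.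

Step 7
Reactants: 8 (S)-2-allyl-4-(3,4-dimethoxyphenyl)cyclopent-2-en-1-one; 10 3,3-dimethoxypropanal
Product: 12 (4R,5R)-2-allyl-4-(3,4-dimethoxyphenyl)-5-(1-hydroxy-3,3-dimethoxypropyl)cyclopent-2-en-1-one (4,5-trans; carbinol epimers), via lithium dienolate 11 (not isolated)
Conditions: LiN(iPr)2, THF, −78 °C; then 10, −78 °C; AcOH quench at −78 °C
Reagents that add atoms: none
Why: In this kinetic lithium aldol addition the amide base should remove the α′-proton faster than the γ-benzylic one, and the cross-conjugated dienolate should add to the aldehyde anti to the neighbouring aryl group, setting the chain-bearing centre (later C1) trans to it; the carbinol configuration is irrelevant because that carbon becomes the C2 ketone.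

Step 8
Reactants: 12 (4R,5R)-2-allyl-4-(3,4-dimethoxyphenyl)-5-(1-hydroxy-3,3-dimethoxypropyl)cyclopent-2-en-1-one
Product: 13 (4R,5R)-2-allyl-5-[1-(tert-butyldimethylsilyloxy)-3,3-dimethoxypropyl]-4-(3,4-dimethoxyphenyl)cyclopent-2-en-1-one (4,5-trans; silyl ether carbon as either epimer)
Conditions: TBSCl, imidazole, DMF, 25 °C
Reagents that add atoms: tert-butyldimethylsilyl chloride CC(C)(C)[Si](C)(C)Cl
Why: Silylation of the secondary alcohol under Corey conditions should block retro-aldol cleavage and β-elimination while sparing the dimethyl acetal, which silyl triflate–base mixtures could cleave.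

Step 9
Reactants: 13 (4R,5R)-2-allyl-5-[1-(tert-butyldimethylsilyloxy)-3,3-dimethoxypropyl]-4-(3,4-dimethoxyphenyl)cyclopent-2-en-1-one
Product: 15 (1R,5S,6R,7R)-5-allyl-2-(tert-butyldimethylsilyloxy)-7-(3,4-dimethoxyphenyl)-4-methoxy-6-methylbicyclo[3.2.1]octan-8-one (aryl exo; methyl endo; C2/C4 epimer mixtures), via trimethylsilyl enol ether 14 (not isolated)
Conditions: Me2CuLi (from MeLi and CuI), Me3SiCl, THF, −78 °C; Et3N, pentane, filtration, solvent exchange; TiCl4, CH2Cl2, −78 °C
Reagents that add atoms: lithium dimethylcuprate [Li+].C[Cu-]C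
Why: The cuprate, accelerated by Me3SiCl, should add methyl to the β-carbon C6 with O-silylation of the enolate, fixing the enol ether double bond between C8 and the allyl-bearing C5; TiCl4 then ionises the dimethyl acetal to a methoxy-oxocarbenium ion at C4, which C5 attacks with loss of the silyl group. The closest known reaction types are the Me3SiCl-promoted organocuprate conjugate addition with enolate silylation and the intramolecular Mukaiyama addition of a silyl enol ether to a tethered acetal giving a bridged ketone. The six-membered ring C1–C2–C3–C4–C5–C8 closes in a 6-(enolendo)-exo-trig mode, the enol ether double bond lying inside and the oxocarbenium C=O bond outside the new ring. C6 is controlled by the adjacent C7 aryl group, the cuprate attacking the opposite face as with other 4-substituted cyclopentenones, and C5 by the tether, which is anchored at C1 trans to the aryl group and can reach C5 only on its own face, forcing the allyl group outward. The step needs 1,4- over 1,2-addition and bond formation at the fully substituted C5 and not at C1; both are secured because the conjugate addition makes the enol ether regiospecifically and it never equilibrates, while C2 and C4 may form as epimers since both become trigonal later.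

Step 10
Reactants: 15 (1R,5S,6R,7R)-5-allyl-2-(tert-butyldimethylsilyloxy)-7-(3,4-dimethoxyphenyl)-4-methoxy-6-methylbicyclo[3.2.1]octan-8-one
Product: 16 (1R,5S,6R,7R)-5-allyl-7-(3,4-dimethoxyphenyl)-2-hydroxy-4-methoxy-6-methylbicyclo[3.2.1]octan-8-one (C2/C4 epimer mixtures)
Conditions: HF·pyridine, pyridine, THF, 0 to 25 °C
Reagents that add atoms: none
Why: Fluoride-mediated desilylation under buffered, non-basic conditions should free the C2 alcohol without retro-aldol cleavage of the C2–C1–C8 β-hydroxy ketone.

Step 11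
Reactants: 16 (1R,5S,6R,7R)-5-allyl-7-(3,4-dimethoxyphenyl)-2-hydroxy-4-methoxy-6-methylbicyclo[3.2.1]octan-8-one
Product: 17 (1R,5S,6R,7R)-5-allyl-7-(3,4-dimethoxyphenyl)-4-methoxy-6-methylbicyclo[3.2.1]octane-2,8-dione (C4 epimers)
Conditions: Dess–Martin periodinane, NaHCO3, CH2Cl2, 25 °C
Reagents that add atoms: none
Why: Dess–Martin oxidation should convert the C2 alcohol into the ketone at neutral pH, and the resulting 1,3-dione cannot enolise at the bridgehead C1 (Bredt strain), so C1 is configurationally safe.

Step 12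
Reactants: 17 (1R,5S,6R,7R)-5-allyl-7-(3,4-dimethoxyphenyl)-4-methoxy-6-methylbicyclo[3.2.1]octane-2,8-dione
Product: 19 (1S,5S,6R,7R)-5-allyl-7-(3,4-dimethoxyphenyl)-3-hydroxy-4-methoxy-6-methylbicyclo[3.2.1]octane-2,8-dione (C3/C4 epimers), via sodium enolate 18 (not isolated)
Conditions: NaN(SiMe3)2, THF, −78 °C; 2-(phenylsulfonyl)-3-phenyloxaziridine, −78 °C; AcOH quench
Reagents that add atoms: 2-(phenylsulfonyl)-3-phenyloxaziridine O=S(=O)(c1ccccc1)N1OC1c1ccccc1
Why: In this Davis enolate hydroxylation the hindered amide can deprotonate only C3 (C1 is a bridgehead and C8 has no other α-hydrogen), and the enolate should take oxygen from the N-sulfonyloxaziridine at −78 °C, where loss of the C4 methoxide is slow; the C3 configuration is irrelevant.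

Step 13
Reactants: 19 (1S,5S,6R,7R)-5-allyl-7-(3,4-dimethoxyphenyl)-3-hydroxy-4-methoxy-6-methylbicyclo[3.2.1]octane-2,8-dione
Product: 20 (1S,5S,6R,7R)-5-allyl-7-(3,4-dimethoxyphenyl)-3-hydroxy-6-methylbicyclo[3.2.1]oct-3-ene-2,8-dione
Conditions: DBU, CH2Cl2, 25 °C
Reagents that add atoms: none
Why: E1cB β-elimination through the C2/C3 enolate should expel the C4 methoxide and give the C3=C4 enol of the 2,3-dione (diosphenol), the only enol possible because C1 is a bridgehead.

Step 14
Reactants: 20 (1S,5S,6R,7R)-5-allyl-7-(3,4-dimethoxyphenyl)-3-hydroxy-6-methylbicyclo[3.2.1]oct-3-ene-2,8-dione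
Product: 21 kadsurenin D, (1S,5S,6R,7R)-5-allyl-7-(3,4-dimethoxyphenyl)-3-methoxy-6-methylbicyclo[3.2.1]oct-3-ene-2,8-dione
Conditions: Me2SO4, K2CO3, acetone, 25 °C
Reagents that add atoms: dimethyl sulfate COS(=O)(=O)OC
Why: Williamson-type O-methylation of the acidic diosphenol hydroxyl with a hard methylating agent should give the methyl enol ether, and the non-nucleophilic carbonate spares the non-enolisable 1,3-dione from retro-Claisen cleavage.

**Compound list**

1 | 3,4-dimethoxyaniline | COc1ccc(N)cc1OC | starting material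
2 | 3,4-dimethoxybenzenediazonium tetrafluoroborate | COc1ccc([N+]#N)cc1OC.F[B-](F)(F)F | intermediate
3 | cyclopent-3-en-1-ol | OC1CC=CC1 | starting material
4 | (1R,4S)-4-(3,4-dimethoxyphenyl)cyclopent-2-en-1-ol (cis) | O[C@H]1C=C[C@@H](c2ccc(OC)c(OC)c2)C1 | intermediate
5 | (S)-4-(3,4-dimethoxyphenyl)cyclopent-2-en-1-one | O=C1C=C[C@@H](c2ccc(OC)c(OC)c2)C1 | intermediate
6 | (S)-4-(3,4-dimethoxyphenyl)-2-iodocyclopent-2-en-1-one | O=C1C(I)=C[C@@H](c2ccc(OC)c(OC)c2)C1 | intermediate
7 | allyltributylstannane | C=CC[Sn](CCCC)(CCCC)CCCC | starting material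
8 | (S)-2-allyl-4-(3,4-dimethoxyphenyl)cyclopent-2-en-1-one | C=CCC1=C[C@@H](c2ccc(OC)c(OC)c2)CC1=O | intermediate
9 | methyl 3,3-dimethoxypropanoate | COC(=O)CC(OC)OC | starting material
10 | 3,3-dimethoxypropanal | O=CCC(OC)OC | intermediate
11 | lithium dienolate of 8 (enolate across C1=C5, C2=C3 retained, aryl centre unchanged) | C=CCC1=C[C@@H](c2ccc(OC)c(OC)c2)C=C1[O-].[Li+] | intermediate
12 | (4R,5R)-2-allyl-4-(3,4-dimethoxyphenyl)-5-(1-hydroxy-3,3-dimethoxypropyl)cyclopent-2-en-1-one (4,5-trans; carbinol epimers) | C=CCC1=C[C@@H](c2ccc(OC)c(OC)c2)[C@H](C(O)CC(OC)OC)C1=O | intermediate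
13 | (4R,5R)-2-allyl-5-[1-(tert-butyldimethylsilyloxy)-3,3-dimethoxypropyl]-4-(3,4-dimethoxyphenyl)cyclopent-2-en-1-one (4,5-trans; silyl ether carbon as either epimer) | C=CCC1=C[C@@H](c2ccc(OC)c(OC)c2)[C@H](C(O[Si](C)(C)C(C)(C)C)CC(OC)OC)C1=O | intermediate
14 | trimethylsilyl enol ether of the conjugate adduct: 2-allyl-5-[1-(tert-butyldimethylsilyloxy)-3,3-dimethoxypropyl]-4-(3,4-dimethoxyphenyl)-3-methyl-1-(trimethylsilyloxy)cyclopent-1-ene (methyl trans to aryl, aryl trans to the chain) | C=CCC1=C(O[Si](C)(C)C)[C@@H](C(O[Si](C)(C)C(C)(C)C)CC(OC)OC)[C@H](c2ccc(OC)c(OC)c2)[C@H]1C | intermediate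
15 | (1R,5S,6R,7R)-5-allyl-2-(tert-butyldimethylsilyloxy)-7-(3,4-dimethoxyphenyl)-4-methoxy-6-methylbicyclo[3.2.1]octan-8-one (aryl exo, methyl endo; C2/C4 epimer mixtures) | C=CC[C@]12C(OC)CC(O[Si](C)(C)C(C)(C)C)[C@H](C1=O)[C@H](c1ccc(OC)c(OC)c1)[C@H]2C | intermediate
16 | (1R,5S,6R,7R)-5-allyl-7-(3,4-dimethoxyphenyl)-2-hydroxy-4-methoxy-6-methylbicyclo[3.2.1]octan-8-one (C2/C4 epimer mixtures) | C=CC[C@]12C(OC)CC(O)[C@H](C1=O)[C@H](c1ccc(OC)c(OC)c1)[C@H]2C | intermediate
17 | (1R,5S,6R,7R)-5-allyl-7-(3,4-dimethoxyphenyl)-4-methoxy-6-methylbicyclo[3.2.1]octane-2,8-dione (C4 epimers) | C=CC[C@]12C(OC)CC(=O)[C@H](C1=O)[C@H](c1ccc(OC)c(OC)c1)[C@H]2C | intermediate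
18 | sodium C2–C3 enolate of 17 | C=CC[C@]12C(OC)C=C([O-])[C@H](C1=O)[C@H](c1ccc(OC)c(OC)c1)[C@H]2C.[Na+] | intermediate
19 | (1S,5S,6R,7R)-5-allyl-7-(3,4-dimethoxyphenyl)-3-hydroxy-4-methoxy-6-methylbicyclo[3.2.1]octane-2,8-dione (C3/C4 epimers) | C=CC[C@]12C(OC)C(O)C(=O)[C@H](C1=O)[C@H](c1ccc(OC)c(OC)c1)[C@H]2C | intermediate
20 | (1S,5S,6R,7R)-5-allyl-7-(3,4-dimethoxyphenyl)-3-hydroxy-6-methylbicyclo[3.2.1]oct-3-ene-2,8-dione | C=CC[C@]12C=C(O)C(=O)[C@H](C1=O)[C@H](c1ccc(OC)c(OC)c1)[C@H]2C | intermediate
21 | kadsurenin D, (1S,5S,6R,7R)-5-allyl-7-(3,4-dimethoxyphenyl)-3-methoxy-6-methylbicyclo[3.2.1]oct-3-ene-2,8-dione | C=CC[C@]12C=C(OC)C(=O)[C@H](C1=O)[C@H](c1ccc(OC)c(OC)c1)[C@H]2C | target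

**Step count**

Total: 14 steps. Longest linear sequence: 13 steps (steps 1–5 and 7–14, from 3,4-dimethoxyaniline); step 6 is a one-step side branch.

**Steps most likely to fail**

1. Step 9. The bridging closure may be slow, because C5 is fully substituted and the incoming C4 must pass the endo methyl group on C6; protodesilylation of the enol ether, Lewis acid induced loss of the silyl ether or loss of methanol from the oxocarbenium ion could then win. Fallback, setting out from 13: the cuprate addition is run as before but worked up with dilute acid, so that enol ether 14 is hydrolysed to the 3-methylcyclopentanone F1. The acetal is unmasked with LiBF4 in wet MeCN to give the keto aldehyde F2. An acid-catalysed intramolecular aldol addition (TsOH, benzene), in which only the C5 enol can reach the aldehyde through a six-membered transition state, should give the bridged ketol F3. Its C4 hydroxyl is methylated with Me3OBF4 and 1,8-bis(dimethylamino)naphthalene, which returns to the route at 15.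

2. Step 7. Deprotonation may occur at the benzylic γ-carbon instead of the α′-carbon, eroding the aryl stereocentre and moving the double bond; the base may also strip methanol from the aldehyde, and the aldolate may revert on warming. Fallback, setting out from 8: the enolate is made by soft enolisation instead of by a strong amide base. nBu2BOTf and iPr2NEt in CH2Cl2 at −78 °C should give the dibutylboron dienolate F4, which undergoes a boron aldol addition to 10; oxidative work-up (H2O2, pH 7 buffer, MeOH, 0 °C) returns to the route at 12.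

3. Step 12. The enolate 18 may lose the C4 methoxide before oxygen transfer, or add to the sulfonimine by-product. Fallback, setting out from 17, uses that elimination deliberately. DBU in CH2Cl2 should give the enedione F5; nucleophilic Weitz–Scheffer epoxidation with tert-butyl hydroperoxide and DBU, which leaves the allyl group alone, gives the epoxy dione F6; acid-catalysed isomerisation (cat. H2SO4, AcOH) opens the epoxide to the diosphenol, returning to the route at 20.

**Further compounds**

F1 | step 9 | 2-allyl-5-[1-(tert-butyldimethylsilyloxy)-3,3-dimethoxypropyl]-4-(3,4-dimethoxyphenyl)-3-methylcyclopentan-1-one (3,4-trans, 4,5-trans; C2 epimers) | C=CCC1C(=O)[C@@H](C(O[Si](C)(C)C(C)(C)C)CC(OC)OC)[C@H](c2ccc(OC)c(OC)c2)[C@H]1C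
F2 | step 9 | 3-[3-allyl-5-(3,4-dimethoxyphenyl)-4-methyl-2-oxocyclopentyl]-3-(tert-butyldimethylsilyloxy)propanal (ring configuration as F1) | C=CCC1C(=O)[C@@H](C(O[Si](C)(C)C(C)(C)C)CC=O)[C@H](c2ccc(OC)c(OC)c2)[C@H]1C
F3 | step 9 | 5-allyl-2-(tert-butyldimethylsilyloxy)-7-(3,4-dimethoxyphenyl)-4-hydroxy-6-methylbicyclo[3.2.1]octan-8-one (ring configuration as 15; C2/C4 epimers) | C=CC[C@]12C(O)CC(O[Si](C)(C)C(C)(C)C)[C@H](C1=O)[C@H](c1ccc(OC)c(OC)c1)[C@H]2C
F4 | step 7 | dibutylboron dienolate of 8 | C=CCC1=C[C@@H](c2ccc(OC)c(OC)c2)C=C1OB(CCCC)CCCC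
F5 | step 12 | 5-allyl-7-(3,4-dimethoxyphenyl)-6-methylbicyclo[3.2.1]oct-3-ene-2,8-dione (ring configuration as 21) | C=CC[C@]12C=CC(=O)[C@H](C1=O)[C@H](c1ccc(OC)c(OC)c1)[C@H]2C
F6 | step 12 | 5-allyl-7-(3,4-dimethoxyphenyl)-3,4-epoxy-6-methylbicyclo[3.2.1]octane-2,8-dione (ring configuration as 21; epoxide face not defined) | C=CC[C@]12C3OC3C(=O)[C@H](C1=O)[C@H](c1ccc(OC)c(OC)c1)[C@H]2C
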